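Read the clock first.

| flask | starting material | first nucleophile | second nucleophile | remark | time |
|---|---|---|---|---|---|
| amber | 30 mM | 3 equiv | 1.2 equiv | run made earlier |  |
| red | 30 mM | 3 equiv | 0.60 equiv | run made earlier |  |
| Wednesday's | 30 mM | 3.00 equiv | 1.20 equiv | a closed flask charged with all of it at once and left for 80 min | 80 min |
| Saturday's | 30 mM | 3.00 equiv | 1.20 equiv (fed, over 64.0 min) | a stirred flask in which second nucleophile is dosed at a steady rate over 64.0 min without added volume, worked up at 80 min | 80 min |
| Thursday's | 30 mM | 3.00 equiv | 1.20 equiv | a single well-mixed tank run continuously and read at steady state, 80 min in it on average |  |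
| Friday's | 30 mM (fed, over 64.0 min) | 3.00 equiv | 1.20 equiv | a stirred flask in which starting material is dosed at a steady rate over 64.0 min without added volume, worked up at 80 min | 80 min |

| run | time / min | target / % | starting material / % |
|---|---|---|---|
| amber | 12.0 | 13 | 0 |
| amber | 25.0 | 9 | 2 |
| amber | 40.0 | 8 | 2 |
| amber | 50.0 | 7 | 1 |
| amber | 60.0 | 8 | 0 |
| amber | 80.0 | 8 | 1 |
| red | 2.50 | 38 | 9 |
| red | 5.00 | 19 | 1 |
| red | 8.00 | 14 | 0 |
| red | 10.0 | 9 | 0 |
| red | 12.0 | 12 | 1 |
| red | 15.0 | 7 | 0 |

(scatter of a reading: 2 percentage points)

- the set-up with the highest amount of target at the outlet or at the end, in percent of the starting material put in ("none" if the first two lie within 2 percentage points) (Wednesday's / Saturday's / Thursday's / Friday's / none)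
- amount of target at the outlet or at the end, in percent of the starting material put in, Wednesday's
- amount of target at the outlet or at the end, in percent of the starting material put in, Saturday's
- amount of target at the outlet or at the end, in percent of the starting material put in, Thursday's
- amount of target at the outlet or at the end, in percent of the starting material put in, Friday's

- the stated concentrations are those of everything mixed, before any reaction; amounts are the same in each set-up
- the feed brings no volume worth counting
- the earlier runs were made in a closed, stirred flask
- a reading or a percentage of target counts all its forms, free or not

1. The red run holds 9% of its starting material at 2.50 min. Taken as a first-order fall, that reading gives a mean life τ of 1.04 min, with the scatter of the reading in it.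

2. A fed flask has a second clock, the dosing time. I call the overlap, ω, the share of a steady feed that arrives during one life τ, here 1.62%.

3. I follow one molecule of starting material in Saturday's. It stands from the start beside the whole first nucleophile, and τ is far shorter than the dosing time. During that life, 0.0195 equiv of second nucleophile comes in, far less than the 3.00 equiv of first nucleophile charged.

4. I assume that the two nucleophiles compete at a fork, a question of selectivity, though the readings show neither path. In Saturday's, then, the molecule meets hardly any of the second nucleophile's charge.

5. My reckoning: I expect Wednesday's to repeat amber's readings from 25.0 min on, which average 8.00%. I expect Saturday's above that average, and best. In Friday's and Thursday's, starting material comes in among both nucleophiles, and I expect no gain over that average.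

6. The forecast gives 8% for Wednesday's, 9% for Saturday's, 11.5% for Thursday's and 10% for Friday's, with best: none. Its words: “The differences are small, so I call no clear winner.” My reckoning parts from it on the best set-up: I name Saturday's.

7. The flasks give 8.19% for Wednesday's, 18.3% for Saturday's, 4.53% for Thursday's and 0.815% for Friday's. Best: Saturday's.

    starting material ⇌ intermediate (K = 0.130, k = 1.30 min⁻¹)
    first nucleophile + intermediate → target (k = 610 M⁻¹ min⁻¹)
    second nucleophile + intermediate → other capture product (k = 900 M⁻¹ min⁻¹)
    second nucleophile + target ⇌ idle adduct, settled at all times (K = 88.0 M⁻¹)
    2 first nucleophile → self-condensation product (k = 6.40 M⁻¹ min⁻¹)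
    target ⇌ isomer of the product (K = 16.0, k = 0.560 min⁻¹)

8. Saturday's, with an ω of 1.62%, ends with 3.13% of other capture product, against 45.4% in Wednesday's. In Friday's, at 0.815 min, first nucleophile goes into self-condensation product 220 times as fast as into target, half of that step's turnover is done by 0.815 min against a dosing time of 64.0 min, and Friday's ends with 91.7% of other capture product. Friday's flask with 0.300 equiv of second nucleophile has the same ω, and it ends with 0% of first nucleophile, 0% of second nucleophile and 45.1% of starting material.

(Readings and results come from a simulation with constants of no real substance; scatter was added.)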